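**Retrosynthetic overview**

- The γ-lactone ring O1–C2(=O)–C3(=CH2)–C4(CO2H)–C5(chain) is opened at O1–C5 to the seco diacid (R)-2-methylidene-3-(15-oxohexadecyl)butanedioic acid. In this diacid C5 is a plain CH2 that is β to the C4 carboxyl and γ to the C2 carboxyl, and the route rests on that double relation.
- The C3 methylene comes from carboxylation and decarboxylative Mannich methylenation of an (R)-2-alkylsuccinic 4-tert-butyl ester. The C4 stereocentre comes from an Evans alkylation of an octadec-17-enoyl oxazolidinone with tert-butyl bromoacetate.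
- The C18 chain comes from a copper-catalysed coupling of hept-6-enyl Grignard reagent with 11-bromoundecanoic acid. The terminal alkene is the masked methyl ketone and is oxidised (Wacker) only after the enolate steps.
- Ring order: the single ring, the γ-lactone, is closed in the last step by carboxylate-directed palladation of C5–H and C–O bond formation.

Key step: step 9

Remark: ring atoms are called O1, C2 (lactone C=O), C3 (=CH2), C4 (CO2H) and C5 (chain) throughout. The target SMILES is the cis isomer, (2S,3S) in oxolane numbering, with a 14-oxopentadecyl chain.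

**Route**

Step 1
Reactants: 1 7-bromohept-1-ene; 2 11-bromoundecanoic acid
Product: 5 octadec-17-enoic acid, via hept-6-enylmagnesium bromide 3 (not isolated), via chloromagnesium 11-bromoundecanoate 4 (not isolated)
Conditions: 1, Mg, THF, 40 °C; separately 2, MeMgCl (1.0 equiv), THF, −20 °C; combine, Li2CuCl4 (3 mol%), −20 °C → rt; 1 M HCl
Reagents that add atoms: none
Why: Copper-catalysed sp3–sp3 Grignard cross-coupling (Kochi coupling) should take place only at the primary C–Br bond, because the magnesium carboxylate does not add Grignard reagent at −20 °C and the terminal alkene is inert.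

Step 2
Reactants: 5 octadec-17-enoic acid; 6 (4S)-4-benzyl-1,3-oxazolidin-2-one
Product: 8 (4S)-4-benzyl-3-(octadec-17-enoyl)-1,3-oxazolidin-2-one, via octadec-17-enoic pivalic anhydride 7 (not isolated)
Conditions: PivCl, Et3N, THF, −20 °C; then LiCl, 6, −20 °C → rt
Reagents that add atoms: none
Why: Mixed-anhydride N-acylation of the oxazolidinone; the nucleophile should attack the unhindered fatty acyl carbon and not the pivaloyl carbon.

Step 3
Reactants: 8 (4S)-4-benzyl-3-(octadec-17-enoyl)-1,3-oxazolidin-2-one; 9 tert-butyl bromoacetate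
Product: 11 tert-butyl (3R)-3-{[(4S)-4-benzyl-2-oxo-1,3-oxazolidin-3-yl]carbonyl}nonadec-18-enoate, via sodium (Z)-enolate of the acyl oxazolidinone 10 (not isolated)
Conditions: NaHMDS (1.1 equiv), THF, −78 °C; then 9, −78 → −40 °C
Reagents that add atoms: none
Why: Evans asymmetric alkylation; the chelated (Z)-enolate should be alkylated on the face away from the benzyl group, which sets the future C4 centre as (R).

Step 4
Reactants: 11 tert-butyl (3R)-3-{[(4S)-4-benzyl-2-oxo-1,3-oxazolidin-3-yl]carbonyl}nonadec-18-enoate
Product: 13 (2R)-2-(2-tert-butoxy-2-oxoethyl)octadec-17-enoic acid, via (2R)-2-(2-tert-butoxy-2-oxoethyl)octadec-17-eneperoxoic acid 12 (not isolated)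
Conditions: LiOH, 30% H2O2, THF/H2O 3:1, 0 °C; then aq. Na2SO3; HCl to pH 3
Reagents that add atoms: hydrogen peroxide, OO
Why: Hydroperoxide cleavage of the exocyclic imide carbonyl (Evans LiOOH hydrolysis) should free the acid without racemisation, and the tert-butyl ester and the alkene should survive at 0 °C.

Step 5
Reactants: 13 (2R)-2-(2-tert-butoxy-2-oxoethyl)octadec-17-enoic acid
Product: 15 (3R)-2-(tert-butoxycarbonyl)-3-(hexadec-15-en-1-yl)butanedioic acid (C2 epimers), via dilithium carboxylate ester-enolate dianion 14 (not isolated)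
Conditions: LDA (commercial, 2.3 equiv), THF, −78 °C; CO2 (g), −78 → −20 °C; cold 1 M HCl
Reagents that add atoms: carbon dioxide, O=C=O
Why: Dianion chemistry of a succinic half-ester; the lithium carboxylate shields its own α-hydrogen (C4–H), so the second equivalent of base should enolise only the CH2 next to the ester, and that enolate is C-carboxylated.

Step 6
Reactants: 15 (3R)-2-(tert-butoxycarbonyl)-3-(hexadec-15-en-1-yl)butanedioic acid
Product: 17 (2R)-2-[3-(tert-butoxy)-3-oxoprop-1-en-2-yl]octadec-17-enoic acid, via diethylaminomethyl Mannich adduct 16 (not isolated)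
Conditions: (CH2O)n, Et2NH, EtOAc, 60 °C
Reagents that add atoms: formaldehyde (as paraformaldehyde), C=O
Why: Decarboxylative Mannich methylenation of a malonic half-ester; aminomethylation at the malonate carbon followed by loss of CO2 and Et2NH should give the 2-substituted acrylate, while C4 stays the α-carbon of a carboxylate salt and is not deprotonated.

Step 7
Reactants: 17 (2R)-2-[3-(tert-butoxy)-3-oxoprop-1-en-2-yl]octadec-17-enoic acid
Product: 18 (2R)-2-[3-(tert-butoxy)-3-oxoprop-1-en-2-yl]-17-oxooctadecanoic acid
Conditions: PdCl2 (10 mol%), Cu(OAc)2 (20 mol%), O2 (1 atm), DMA/H2O 7:1, rt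
Reagents that add atoms: water, O
Why: Tsuji–Wacker oxidation; Markovnikov hydroxypalladation should occur only at the monosubstituted terminal alkene, because the electron-poor 1,1-disubstituted acrylate does not undergo it.

Step 8
Reactants: 18 (2R)-2-[3-(tert-butoxy)-3-oxoprop-1-en-2-yl]-17-oxooctadecanoic acid
Product: 19 (3R)-2-methylidene-3-(15-oxohexadecyl)butanedioic acid
Conditions: TFA/CH2Cl2 1:3, 0 °C → rt
Reagents that add atoms: none
Why: Acidolysis of the tert-butyl ester with loss of isobutene; acid-only conditions should avoid the base-induced shift of the exocyclic double bond that would destroy C4.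

Step 9
Reactants: 19 (3R)-2-methylidene-3-(15-oxohexadecyl)butanedioic acid
Product: 20 allo-pertusaric acid, (2S,3S)-4-methylidene-5-oxo-2-(14-oxopentadecyl)oxolane-3-carboxylic acid
Conditions: Pd(OAc)2 (10 mol%), bidentate quinoline–pyridone ligand of the type that favours a five-membered palladacycle (12 mol%), tBuOOH (70% aq., 2.5 equiv), NaOAc (0.5 equiv), HFIP, 60 °C
Reagents that add atoms: none
Why: Proposed new method: the C4 carboxylate binds Pd(II) and, with the pyridone ligand as internal base, one C5–H bond is cleaved by concerted metalation–deprotonation to a five-membered palladacycle; tBuOOH should oxidise this to Pd(IV) before β-hydride elimination can intervene, the C2 carboxylate completes a six-membered O,C-chelate on the same metal, and C–O reductive elimination from that chelate forms O1–C5 and returns Pd(II). The closest known reaction type is the Pd(II)/Pd(IV) carboxylate-directed β- and γ-C(sp3)–H lactonisation of free aliphatic acids and diacids in HFIP; not yet shown are a 1,4-diacid of the itaconic type, an existing α-stereocentre that must steer the new C–O bond, and a free acrylic acid in the same molecule. The γ-lactone is closed by ring-contracting C–O reductive elimination from the six-membered pallada-lactone, formally a 5-exo-tet closure of the C2 carboxylate oxygen onto C5. The new C5 centre is controlled by the C4 centre: palladation should take the C5–H that leaves the chain trans to the itaconyl arm on the palladacycle, and inner-sphere C–O formation with retention at C5 then places the chain cis to the C4 carboxyl, which is the (2S,3S) target. The step needs site selectivity for C5 and retention at C5; C5 is the only sp3 carbon that is β to one carboxylate and γ to the other, so only there can both acids sit on one palladium, and this O,C,O chelation is also what holds the C2 carboxylate cis to the Pd–C5 bond for the retentive closure.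

**Compound list**

1 | 7-bromohept-1-ene | C=CCCCCCBr | starting material
2 | 11-bromoundecanoic acid | OC(=O)CCCCCCCCCCBr | starting material
3 | hept-6-enylmagnesium bromide (not isolated) | C=CCCCCC[Mg]Br | intermediate
4 | chloromagnesium 11-bromoundecanoate (not isolated) | BrCCCCCCCCCCC(=O)O[Mg]Cl | intermediate
5 | octadec-17-enoic acid | C=CCCCCCCCCCCCCCCCC(=O)O | intermediate
6 | (4S)-4-benzyl-1,3-oxazolidin-2-one | O=C1N[C@@H](Cc2ccccc2)CO1 | starting material
7 | octadec-17-enoic pivalic anhydride (not isolated) | C=CCCCCCCCCCCCCCCCC(=O)OC(=O)C(C)(C)C | intermediate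
8 | (4S)-4-benzyl-3-(octadec-17-enoyl)-1,3-oxazolidin-2-one | C=CCCCCCCCCCCCCCCCC(=O)N1[C@@H](Cc2ccccc2)COC1=O | intermediate
9 | tert-butyl bromoacetate | CC(C)(C)OC(=O)CBr | starting material
10 | sodium (Z)-enolate of 8 (not isolated) | [Na+].[O-]/C(=C\CCCCCCCCCCCCCCC=C)N1[C@@H](Cc2ccccc2)COC1=O | intermediate
11 | tert-butyl (3R)-3-{[(4S)-4-benzyl-2-oxo-1,3-oxazolidin-3-yl]carbonyl}nonadec-18-enoate | C=CCCCCCCCCCCCCCC[C@@H](C(=O)N1[C@@H](Cc2ccccc2)COC1=O)CC(=O)OC(C)(C)C | intermediate
12 | (2R)-2-(2-tert-butoxy-2-oxoethyl)octadec-17-eneperoxoic acid (not isolated) | C=CCCCCCCCCCCCCCC[C@@H](C(=O)OO)CC(=O)OC(C)(C)C | intermediate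
13 | (2R)-2-(2-tert-butoxy-2-oxoethyl)octadec-17-enoic acid | C=CCCCCCCCCCCCCCC[C@@H](C(=O)O)CC(=O)OC(C)(C)C | intermediate
14 | dilithium carboxylate ester-enolate dianion of 13 (not isolated) | [Li+].[Li+].C=CCCCCCCCCCCCCCC[C@@H](C(=O)[O-])C=C([O-])OC(C)(C)C | intermediate
15 | (3R)-2-(tert-butoxycarbonyl)-3-(hexadec-15-en-1-yl)butanedioic acid (C2 epimers) | C=CCCCCCCCCCCCCCC[C@@H](C(=O)O)C(C(=O)O)C(=O)OC(C)(C)C | intermediate
16 | (3R)-2-(tert-butoxycarbonyl)-2-[(diethylamino)methyl]-3-(hexadec-15-en-1-yl)butanedioic acid (not isolated) | C=CCCCCCCCCCCCCCC[C@@H](C(=O)O)C(CN(CC)CC)(C(=O)O)C(=O)OC(C)(C)C | intermediate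
17 | (2R)-2-[3-(tert-butoxy)-3-oxoprop-1-en-2-yl]octadec-17-enoic acid | C=CCCCCCCCCCCCCCC[C@@H](C(=O)O)C(=C)C(=O)OC(C)(C)C | intermediate
18 | (2R)-2-[3-(tert-butoxy)-3-oxoprop-1-en-2-yl]-17-oxooctadecanoic acid | CC(=O)CCCCCCCCCCCCCC[C@@H](C(=O)O)C(=C)C(=O)OC(C)(C)C | intermediate
19 | (3R)-2-methylidene-3-(15-oxohexadecyl)butanedioic acid | CC(=O)CCCCCCCCCCCCCC[C@H](C(=C)C(=O)O)C(=O)O | intermediate
20 | allo-pertusaric acid, (2S,3S)-4-methylidene-5-oxo-2-(14-oxopentadecyl)oxolane-3-carboxylic acid | C=C1C(=O)O[C@@H](CCCCCCCCCCCCCC(C)=O)[C@H]1C(=O)O | target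

**Step count**

Total steps: 9. Longest linear sequence: 9 steps (from 1 and 2 to 20).

**Steps most likely to fail**

1. Step 9 (proposed new method). Three processes may defeat it. The C–O bond may form by backside attack of an unbound C2 carboxylate on the Pd(IV)–C5 bond, that is with inversion, which would lead to the C5 epimer. The palladacycle may undergo β-hydride elimination before it is oxidised, which would erase C4. The acrylic acid may bind palladium so strongly that C5–H cleavage does not start.
 Fallback (known chemistry; sets out from 1 as its Grignard reagent 3 and from 9, comes back at 20): the C5–O bond is brought in as a carbinol and C4 is then set against it. Copper-catalysed coupling of 3 with commercial methyl 9-bromononanoate (Li2CuCl4, THF/NMP, −10 °C) should give methyl hexadec-15-enoate F1. Crossed Claisen condensation with the lithium enolate of tert-butyl acetate should give tert-butyl 3-oxooctadec-17-enoate F2. Ru-(S)-BINAP hydrogenation of the β-keto ester at low pressure, so that the isolated alkene is kept (a ketoreductase is the alternative), should give tert-butyl (3S)-3-hydroxyoctadec-17-enoate F3. Fráter–Seebach alkylation of its dianion (LDA, 2.2 equiv) with 9 should give the anti product di-tert-butyl (2S)-2-[(1S)-1-hydroxyhexadec-15-en-1-yl]butanedioate F4. TFA removes both tert-butyl groups and the γ-hydroxy acid should close to the cis lactone (2S,3S)-5-oxo-2-(pentadec-14-en-1-yl)oxolane-3-carboxylic acid F5. Dianion carboxylation (LDA, CO2) should give (2S,3S)-5-oxo-2-(pentadec-14-en-1-yl)oxolane-3,4-dicarboxylic acid F6. Decarboxylative Mannich methylenation as in step 6 should give (2S,3S)-4-methylidene-5-oxo-2-(pentadec-14-en-1-yl)oxolane-3-carboxylic acid F7, and Wacker oxidation as in step 7 should give 20.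

2. Step 6. The secondary amine may shift the new exocyclic double bond into the tetrasubstituted, doubly conjugated position, which would destroy C4. It may also add reversibly to the acrylate, and aminomethylation at the crowded malonate carbon may be slow enough for plain decarboxylation back to 13 to compete.
 Fallback (sets out from 13, comes back at 17, bypasses steps 5 and 6): the dianion of 13 (LDA, 2.3 equiv, −78 °C) is trapped with dimethylmethylideneammonium iodide to give the Mannich base (2R)-2-[3-tert-butoxy-1-(dimethylamino)-3-oxopropan-2-yl]octadec-17-enoic acid F8. One equivalent of mCPBA (aq. NaHCO3/CH2Cl2, 0 °C) should oxidise the amine far faster than the terminal alkene and give 3-tert-butoxy-2-[(1R)-1-carboxyheptadec-16-en-1-yl]-N,N-dimethyl-3-oxopropan-1-amine N-oxide F9. Cope elimination of F9 at room temperature, which can only take the hydrogen on C3, should give 17 without any free secondary amine.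

3. Step 7. Palladium hydride may move the terminal double bond along the chain before hydration, giving regioisomeric ketones, and the carboxylate and acrylate may sequester the catalyst.
 Fallback (sets out from 17, comes back at 18): oxymercuration with Hg(OAc)2 in THF/H2O, to which the acrylate is inert, should give the organomercurial (2R)-18-(acetoxymercurio)-2-[3-(tert-butoxy)-3-oxoprop-1-en-2-yl]-17-hydroxyoctadecanoic acid F10. Reduction in the same flask with NaBH4/NaOH should give (2R)-2-[3-(tert-butoxy)-3-oxoprop-1-en-2-yl]-17-hydroxyoctadecanoic acid F11 (C17 epimers), and Dess–Martin oxidation of the secondary alcohol should give 18.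

**Further compounds**

F1 | step 9 | methyl hexadec-15-enoate | C=CCCCCCCCCCCCCCC(=O)OC
F2 | step 9 | tert-butyl 3-oxooctadec-17-enoate | C=CCCCCCCCCCCCCCC(=O)CC(=O)OC(C)(C)C
F3 | step 9 | tert-butyl (3S)-3-hydroxyoctadec-17-enoate | C=CCCCCCCCCCCCCC[C@H](O)CC(=O)OC(C)(C)C
F4 | step 9 | di-tert-butyl (2S)-2-[(1S)-1-hydroxyhexadec-15-en-1-yl]butanedioate | C=CCCCCCCCCCCCCC[C@H](O)[C@@H](C(=O)OC(C)(C)C)CC(=O)OC(C)(C)C
F5 | step 9 | (2S,3S)-5-oxo-2-(pentadec-14-en-1-yl)oxolane-3-carboxylic acid | C1C(=O)O[C@@H](CCCCCCCCCCCCCC=C)[C@H]1C(=O)O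
F6 | step 9 | (2S,3S)-5-oxo-2-(pentadec-14-en-1-yl)oxolane-3,4-dicarboxylic acid (C4 epimers) | OC(=O)C1C(=O)O[C@@H](CCCCCCCCCCCCCC=C)[C@H]1C(=O)O
F7 | step 9 | (2S,3S)-4-methylidene-5-oxo-2-(pentadec-14-en-1-yl)oxolane-3-carboxylic acid | C=C1C(=O)O[C@@H](CCCCCCCCCCCCCC=C)[C@H]1C(=O)O
F8 | step 6 | (2R)-2-[3-tert-butoxy-1-(dimethylamino)-3-oxopropan-2-yl]octadec-17-enoic acid | C=CCCCCCCCCCCCCCC[C@@H](C(=O)O)C(CN(C)C)C(=O)OC(C)(C)C
F9 | step 6 | 3-tert-butoxy-2-[(1R)-1-carboxyheptadec-16-en-1-yl]-N,N-dimethyl-3-oxopropan-1-amine N-oxide | C=CCCCCCCCCCCCCCC[C@@H](C(=O)O)C(C[N+](C)(C)[O-])C(=O)OC(C)(C)C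
F10 | step 7 | (2R)-18-(acetoxymercurio)-2-[3-(tert-butoxy)-3-oxoprop-1-en-2-yl]-17-hydroxyoctadecanoic acid | CC(=O)O[Hg]CC(O)CCCCCCCCCCCCCC[C@@H](C(=O)O)C(=C)C(=O)OC(C)(C)C
F11 | step 7 | (2R)-2-[3-(tert-butoxy)-3-oxoprop-1-en-2-yl]-17-hydroxyoctadecanoic acid | CC(O)CCCCCCCCCCCCCC[C@@H](C(=O)O)C(=C)C(=O)OC(C)(C)C
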